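**Plan**
- Retrosynthesis: the three acetates are removed, then the C8–C9 bond of the seven-membered ring is cut. In that ring the C8 carbinol sits one CH2 (C9) away from C10, which carries the exocyclic C14 methylene; this 3-methylenecycloheptanol array is the retron of a Type II carbonyl-ene reaction between a C8 aldehyde and an isopropenyl group on C1.
- Further cuts: C6–C7 (syn aldol of an isovaleryl unit with a C6 aldehyde on the cyclopentane), then ring contraction back to (S)-carvone (Favorskii), which supplies C1 with its isopropenyl group.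
- Forward: the carvone ring is contracted to the cyclopentane (first ring); a C3 ketone serves to place 4-OH and 3-OH; the C5 ester becomes the C6 aldehyde; the aldol adds C7/C8; the C8 aldehyde then closes the seven-membered ring last; desilylation and acetylation finish.
- Stereochemistry: C1 from (S)-carvone; C5 by equilibration trans to C1; C4 by oxidation anti to the C5 ester; C3 by OH-directed hydride delivery; C6/C7 from the thiazolidinethione auxiliary; C8 in the ene step from the C7 isopropyl group together with a bulky aluminium Lewis acid.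

Key step: step 16

Remark: guaiane numbering is used for the target and, by anticipation, for all intermediates (C1/C5 ring fusion; C2–C4 the other cyclopentane carbons, C4 bearing CH3 and OH; C6–C10 the other cycloheptane carbons, C7 bearing isopropyl, C10 the C14 methylene); with 7-isopropyl β the target is 1βH,5αH (trans-fused), 3β-OAc, 4α-OH, 6α-OAc, 8α-OAc, i.e. (1S,3S,4S,5S,6S,7R,8S).

**Route**

Step 1
Reactants: 1 (S)-(+)-carvone
Product: 2 (1S,4S,6S)-1-methyl-4-(prop-1-en-2-yl)-7-oxabicyclo[4.1.0]heptan-2-one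
Conditions: 30% H2O2, NaOH (cat.), MeOH, 0 °C
Reagents that add atoms: hydrogen peroxide, OO
Why: Weitz–Scheffer nucleophilic epoxidation touches only the enone C=C, and hydroperoxide adds trans to the isopropenyl group, so the oxirane should form on the face opposite to it.

Step 2
Reactants: 2 carvone epoxide
Product: 3 (2R,3S,5S)-2-chloro-3-hydroxy-2-methyl-5-(prop-1-en-2-yl)cyclohexan-1-one
Conditions: LiCl, CF3CO2H, THF, rt
Reagents that add atoms: lithium chloride, [Li+].[Cl-]
Why: Acid-assisted epoxide opening by chloride at the tertiary α-carbon with inversion (trans-diaxial halohydrin formation) gives the α-chloro ketone needed for ring contraction.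

Step 3
Reactants: 3 chlorohydrin
Product: 4 (2R,3S,5S)-2-chloro-2-methyl-3-(oxan-2-yloxy)-5-(prop-1-en-2-yl)cyclohexan-1-one (mixture at the acetal carbon)
Conditions: 3,4-dihydro-2H-pyran, PPTS (cat.), CH2Cl2, rt
Reagents that add atoms: 3,4-dihydro-2H-pyran, C1=COCCC1
Why: Acid-catalysed acetalisation (THP protection) masks the β-hydroxyl so that base cannot re-close the epoxide in the next step.

Step 4
Reactants: 4 THP-protected chloro ketone
Product: 6 methyl (1S,2R,3S,5S)-2-methyl-3-(oxan-2-yloxy)-5-(prop-1-en-2-yl)cyclopentane-1-carboxylate, via cyclopropanone 5 (not isolated)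
Conditions: NaOMe, MeOH, 0 °C → rt
Reagents that add atoms: sodium methoxide, [Na+].[O-]C
Why: Favorskii rearrangement: the α'-enolate displaces the axial chloride to give cyclopropanone 5, methoxide adds and the C(O)–C(CH3) bond breaks, which contracts the ring to the cyclopentane ester with the isopropenyl stereocentre (C1) untouched and the ester at first cis to it (corrected in step 6).

Step 5
Reactants: 6 THP-protected cyclopentane ester
Product: 7 methyl (1S,2R,5S)-2-methyl-3-oxo-5-(prop-1-en-2-yl)cyclopentane-1-carboxylate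
Conditions: CrO3, H2SO4, H2O, acetone, 0 °C
Reagents that add atoms: none
Why: Jones oxidation: the aqueous acid cleaves the THP acetal and chromic acid oxidises the liberated secondary alcohol to the C3 ketone in the same pot, leaving ester and 1,1-disubstituted alkene untouched at 0 °C.

Step 6
Reactants: 7 keto ester (ester cis to isopropenyl)
Product: 8 methyl (1R,2S,5S)-2-methyl-3-oxo-5-(prop-1-en-2-yl)cyclopentane-1-carboxylate
Conditions: NaOMe (0.5 equiv), MeOH, 40 °C
Reagents that add atoms: none
Why: Base-mediated epimerisation under thermodynamic control, through the ketone enolate at C4 and the ester enolate at C5, should give the all-trans isomer with the ester trans to both isopropenyl and methyl, which sets C5 relative to C1.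

Step 7
Reactants: 8 all-trans keto ester
Product: 9 methyl (1R,5S)-2-methyl-5-(prop-1-en-2-yl)-3-(trimethylsilyloxy)cyclopent-2-ene-1-carboxylate
Conditions: TMSCl, NaI, Et3N, MeCN, rt
Reagents that add atoms: chlorotrimethylsilane, C[Si](C)(C)Cl
Why: Silyl enol ether formation under equilibrating conditions (iodotrimethylsilane made in situ, amine base) should give the more substituted C3=C4 enol ether and not the C2=C3 isomer.

Step 8
Reactants: 9 silyl enol ether
Product: 11 methyl (1R,2S,5S)-2-hydroxy-2-methyl-3-oxo-5-(prop-1-en-2-yl)cyclopentane-1-carboxylate, via α-silyloxy ketone 10 (not isolated)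
Conditions: mCPBA (1.0 equiv), NaHCO3, CH2Cl2, −20 °C; then 1 M HCl, THF, 0 °C
Reagents that add atoms: m-chloroperbenzoic acid, OOC(=O)c1cccc(Cl)c1
Why: Rubottom oxidation: the peracid attacks the electron-rich enol ether much faster than the isopropenyl group and from the α face, anti to the adjacent C5 ester, and silyl migration followed by acid hydrolysis of 10 leaves the tertiary 4α-hydroxyl (4β-methyl).

Step 9
Reactants: 11 α-hydroxy ketone
Product: 12 methyl (1R,2S,3S,5S)-2,3-dihydroxy-2-methyl-5-(prop-1-en-2-yl)cyclopentane-1-carboxylate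
Conditions: Me4NBH(OAc)3, AcOH/MeCN, −20 °C
Reagents that add atoms: none
Why: Hydroxyl-directed triacetoxyborohydride reduction (Saksena–Evans type): the C4 hydroxyl binds boron and delivers hydride to C3 from its own α face (also the face anti to the C4 methyl), so the new C3 hydroxyl is β and trans to the C4 hydroxyl, and the ester is not reduced.

Step 10
Reactants: 12 diol ester
Product: 13 methyl (1R,2S,3S,5S)-2-methyl-5-(prop-1-en-2-yl)-2,3-bis(triethylsilyloxy)cyclopentane-1-carboxylate
Conditions: TESOTf (2.5 equiv), 2,6-lutidine, CH2Cl2, −78 → 0 °C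
Reagents that add atoms: triethylsilyl trifluoromethanesulfonate, CC[Si](CC)(CC)OS(=O)(=O)C(F)(F)F
Why: Silyl triflate silylation protects the secondary and the hindered tertiary hydroxyl, so that the later β-oxygenated aldehydes cannot undergo retro-aldol cleavage or lactol formation.

Step 11
Reactants: 13 bis-silyl ether ester
Product: 14 (1R,2S,3S,5S)-2-methyl-5-(prop-1-en-2-yl)-2,3-bis(triethylsilyloxy)cyclopentane-1-carbaldehyde
Conditions: DIBAL-H (1.1 equiv), CH2Cl2, −78 °C; Rochelle salt
Reagents that add atoms: none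
Why: Partial DIBAL-H reduction of the hindered methyl ester should stop at the tetrahedral aluminium hemiacetal at −78 °C and release the C6 aldehyde on work-up without epimerising C5.

Step 12
Reactants: 15 (S)-4-benzyl-1,3-thiazolidine-2-thione; 16 3-methylbutanoyl chloride
Product: 17 (S)-4-benzyl-3-(3-methylbutanoyl)-1,3-thiazolidine-2-thione
Conditions: Et3N, DMAP (cat.), CH2Cl2, 0 °C
Reagents that add atoms: none
Why: DMAP-catalysed N-acylation of the thiazolidinethione with the acid chloride gives the aldol donor.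

Step 13
Reactants: 17 N-isovaleryl thiazolidinethione; 14 cyclopentane carbaldehyde
Product: 19 (S)-4-benzyl-3-[(2S,3R)-3-hydroxy-2-isopropyl-3-[(1S,2S,3S,5S)-2-methyl-5-(prop-1-en-2-yl)-2,3-bis(triethylsilyloxy)cyclopentyl]propanoyl]-1,3-thiazolidine-2-thione, via titanium enolate 18 (not isolated)
Conditions: TiCl4 (1.05 equiv), i-Pr2NEt (1.1 equiv), NMP (2 equiv), CH2Cl2, 0 °C; then 14, −78 → 0 °C; aq. NH4Cl
Reagents that add atoms: none
Why: Titanium-enolate aldol addition of an N-acyl thiazolidinethione: the (Z)-enolate 18, with NMP filling the free site on titanium, reacts through the non-chelated Zimmerman–Traxler chair on the face opposite the benzyl group, so the auxiliary sets C6 and C7 as the "Evans syn" pair (6α-O and 7β-isopropyl in the later ring), in the anti-Felkin sense at C5–C6 that a (Z)-enolate favours with an α-branched aldehyde.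

Step 14
Reactants: 19 aldol adduct
Product: 20 (S)-4-benzyl-3-[(2S,3R)-2-isopropyl-3-[(1S,2S,3S,5S)-2-methyl-5-(prop-1-en-2-yl)-2,3-bis(triethylsilyloxy)cyclopentyl]-3-(triethylsilyloxy)propanoyl]-1,3-thiazolidine-2-thione
Conditions: TESOTf, 2,6-lutidine, CH2Cl2, −78 °C
Reagents that add atoms: triethylsilyl trifluoromethanesulfonate, CC[Si](CC)(CC)OS(=O)(=O)C(F)(F)F
Why: Silylation of the aldol hydroxyl (silyl triflate, hindered base) blocks retro-aldol and β-elimination during reduction and cyclisation.

Step 15
Reactants: 20 silylated aldol adduct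
Product: 21 (2S,3R)-2-isopropyl-3-[(1S,2S,3S,5S)-2-methyl-5-(prop-1-en-2-yl)-2,3-bis(triethylsilyloxy)cyclopentyl]-3-(triethylsilyloxy)propanal
Conditions: DIBAL-H, CH2Cl2, −78 °C; Rochelle salt
Reagents that add atoms: none
Why: The activated N-acyl thiazolidinethione is reduced by DIBAL-H directly to the C8 aldehyde (stable tetrahedral intermediate at −78 °C) with release of the auxiliary and without epimerisation at C7.

Step 16
Reactants: 21 ene precursor (C8 aldehyde with C1 isopropenyl group)
Product: 22 3β,4α,6α-tris(triethylsilyloxy)-1βH,5αH-guai-10(14)-en-8α-ol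
Conditions: MABR (2 equiv, pre-formed from Me3Al and 4-bromo-2,6-di-tert-butylphenol (2 equiv), CH2Cl2, rt), CH2Cl2, −78 → −40 °C; Rochelle salt
Reagents that add atoms: none
Why: The aluminium Lewis acid activates the C8 aldehyde, the terminal CH2 (C9) of the C1 isopropenyl group attacks the carbonyl carbon while positive charge builds at C10, and a hydrogen of the isopropenyl methyl (C14) passes to the carbonyl oxygen, giving the C8 aluminium alkoxide and the C10=C14 exocyclic methylene. The closest known reaction type is the Lewis acid-promoted Type II intramolecular carbonyl-ene cyclisation of ε,ζ-unsaturated aldehydes to 3-methylenecycloheptanols. The seven-membered ring closes by C8–C9 bond formation, endo with respect to the alkene (C9 and C10 both become ring atoms, the tether being attached to the central carbon of the ene unit); it is the only ring formed, and it is trans-fused because the C1 and C5 substituents are already trans on the cyclopentane. C8 is the only new stereocentre: in the chair-like array with C6–OSiEt3 and C7-isopropyl equatorial, a small Lewis acid would be expected to place the complexed oxygen axial (8β), whereas this very bulky aluminium phenoxide is known to reverse that preference in Type II cyclisations and should place the oxygen equatorial, anti to the C7 isopropyl group, giving the 8α (8S) carbinol. The step needs the exo-methylene and not endocyclic alkene isomers (hydrogen transfer from the methyl within the ene array at low temperature), reaction of the isopropenyl group only (no other alkene is present), and survival of the β-silyloxy aldehyde (aprotic, non-basic conditions at −78 °C).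

Step 17
Reactants: 22 tris-silylated hydroazulenol
Product: 23 1βH,5αH-guai-10(14)-ene-3β,4α,6α,8α-tetraol
Conditions: HF·pyridine, pyridine, THF, 0 °C → rt
Reagents that add atoms: none
Why: Fluoride-mediated desilylation under buffered conditions removes the two secondary and the tertiary triethylsilyl ethers without migration of the exocyclic alkene or ionisation of the tertiary alcohol.

Step 18
Reactants: 23 tetraol
Product: 24 3β,6α,8α-triacetoxy-1βH,5αH-guai-10(14)-en-4α-ol (target)
Conditions: Ac2O, pyridine, DMAP (cat.), CH2Cl2, 0 °C → rt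
Reagents that add atoms: acetic anhydride, CC(=O)OC(C)=O
Why: DMAP-catalysed acetylation esterifies the three secondary hydroxyls (C3, C6, C8), while the hindered tertiary C4 hydroxyl should not react under these mild conditions.

**Compound list**

1 | (S)-(+)-carvone, (5S)-2-methyl-5-(prop-1-en-2-yl)cyclohex-2-en-1-one | CC1=CC[C@@H](CC1=O)C(C)=C | starting material
2 | (1S,4S,6S)-1-methyl-4-(prop-1-en-2-yl)-7-oxabicyclo[4.1.0]heptan-2-one (epoxide trans to isopropenyl) | O=C1C[C@@H](C(C)=C)C[C@@H]2O[C@]12C | intermediate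
3 | (2R,3S,5S)-2-chloro-3-hydroxy-2-methyl-5-(prop-1-en-2-yl)cyclohexan-1-one | O=C1C[C@@H](C(C)=C)C[C@H](O)[C@@]1(C)Cl | intermediate
4 | (2R,3S,5S)-2-chloro-2-methyl-3-(oxan-2-yloxy)-5-(prop-1-en-2-yl)cyclohexan-1-one | O=C1C[C@@H](C(C)=C)C[C@H](OC2CCCCO2)[C@@]1(C)Cl | intermediate
5 | 1-methyl-2-(oxan-2-yloxy)-4-(prop-1-en-2-yl)bicyclo[3.1.0]hexan-6-one (carbonyl bridge on the face of the isopropenyl group, oxanyloxy group on the other face) | O=C1[C@H]2[C@@H](C(C)=C)C[C@H](OC3CCCCO3)[C@@]12C | intermediate (not isolated)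
6 | methyl (1S,2R,3S,5S)-2-methyl-3-(oxan-2-yloxy)-5-(prop-1-en-2-yl)cyclopentane-1-carboxylate | COC(=O)[C@H]1[C@@H](C(C)=C)C[C@H](OC2CCCCO2)[C@@H]1C | intermediate
7 | methyl (1S,2R,5S)-2-methyl-3-oxo-5-(prop-1-en-2-yl)cyclopentane-1-carboxylate | COC(=O)[C@H]1[C@@H](C(C)=C)CC(=O)[C@@H]1C | intermediate
8 | methyl (1R,2S,5S)-2-methyl-3-oxo-5-(prop-1-en-2-yl)cyclopentane-1-carboxylate (all-trans) | COC(=O)[C@@H]1[C@@H](C(C)=C)CC(=O)[C@H]1C | intermediate
9 | methyl (1R,5S)-2-methyl-5-(prop-1-en-2-yl)-3-(trimethylsilyloxy)cyclopent-2-ene-1-carboxylate | COC(=O)[C@@H]1[C@@H](C(C)=C)CC(O[Si](C)(C)C)=C1C | intermediate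
10 | methyl (1R,2S,5S)-2-methyl-3-oxo-5-(prop-1-en-2-yl)-2-(trimethylsilyloxy)cyclopentane-1-carboxylate | COC(=O)[C@@H]1[C@@H](C(C)=C)CC(=O)[C@@]1(C)O[Si](C)(C)C | intermediate (not isolated)
11 | methyl (1R,2S,5S)-2-hydroxy-2-methyl-3-oxo-5-(prop-1-en-2-yl)cyclopentane-1-carboxylate | COC(=O)[C@@H]1[C@@H](C(C)=C)CC(=O)[C@@]1(C)O | intermediate
12 | methyl (1R,2S,3S,5S)-2,3-dihydroxy-2-methyl-5-(prop-1-en-2-yl)cyclopentane-1-carboxylate | COC(=O)[C@@H]1[C@@H](C(C)=C)C[C@H](O)[C@@]1(C)O | intermediate
13 | methyl (1R,2S,3S,5S)-2-methyl-5-(prop-1-en-2-yl)-2,3-bis(triethylsilyloxy)cyclopentane-1-carboxylate | COC(=O)[C@@H]1[C@@H](C(C)=C)C[C@H](O[Si](CC)(CC)CC)[C@@]1(C)O[Si](CC)(CC)CC | intermediate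
14 | (1R,2S,3S,5S)-2-methyl-5-(prop-1-en-2-yl)-2,3-bis(triethylsilyloxy)cyclopentane-1-carbaldehyde | O=C[C@@H]1[C@@H](C(C)=C)C[C@H](O[Si](CC)(CC)CC)[C@@]1(C)O[Si](CC)(CC)CC | intermediate
15 | (S)-4-benzyl-1,3-thiazolidine-2-thione | S=C1N[C@@H](Cc2ccccc2)CS1 | starting material
16 | 3-methylbutanoyl chloride | CC(C)CC(Cl)=O | starting material
17 | (S)-4-benzyl-3-(3-methylbutanoyl)-1,3-thiazolidine-2-thione | CC(C)CC(=O)N1[C@@H](Cc2ccccc2)CSC1=S | intermediate
18 | (Z)-trichlorotitanium enolate of 17 | CC(C)/C=C(\O[Ti](Cl)(Cl)Cl)N1[C@@H](Cc2ccccc2)CSC1=S | intermediate (not isolated)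
19 | (S)-4-benzyl-3-[(2S,3R)-3-hydroxy-2-isopropyl-3-[(1S,2S,3S,5S)-2-methyl-5-(prop-1-en-2-yl)-2,3-bis(triethylsilyloxy)cyclopentyl]propanoyl]-1,3-thiazolidine-2-thione | S=C1SC[C@H](Cc2ccccc2)N1C(=O)[C@@H](C(C)C)[C@H](O)[C@@H]1[C@@H](C(C)=C)C[C@H](O[Si](CC)(CC)CC)[C@@]1(C)O[Si](CC)(CC)CC | intermediate
20 | O-triethylsilyl ether of 19 at the aldol (C6) hydroxyl | S=C1SC[C@H](Cc2ccccc2)N1C(=O)[C@@H](C(C)C)[C@H](O[Si](CC)(CC)CC)[C@@H]1[C@@H](C(C)=C)C[C@H](O[Si](CC)(CC)CC)[C@@]1(C)O[Si](CC)(CC)CC | intermediate
21 | (2S,3R)-2-isopropyl-3-[(1S,2S,3S,5S)-2-methyl-5-(prop-1-en-2-yl)-2,3-bis(triethylsilyloxy)cyclopentyl]-3-(triethylsilyloxy)propanal | O=C[C@@H](C(C)C)[C@H](O[Si](CC)(CC)CC)[C@@H]1[C@@H](C(C)=C)C[C@H](O[Si](CC)(CC)CC)[C@@]1(C)O[Si](CC)(CC)CC | intermediate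
22 | 3β,4α,6α-tris(triethylsilyloxy)-1βH,5αH-guai-10(14)-en-8α-ol | C=C1C[C@H](O)[C@@H](C(C)C)[C@H](O[Si](CC)(CC)CC)[C@@H]2[C@@H]1C[C@H](O[Si](CC)(CC)CC)[C@@]2(C)O[Si](CC)(CC)CC | intermediate
23 | 1βH,5αH-guai-10(14)-ene-3β,4α,6α,8α-tetraol | C=C1C[C@H](O)[C@@H](C(C)C)[C@H](O)[C@@H]2[C@@H]1C[C@H](O)[C@@]2(C)O | intermediate
24 | 3β,6α,8α-triacetoxy-1βH,5αH-guai-10(14)-en-4α-ol, (1S,3S,4S,5S,6S,7R,8S), CNP0147943.1 | C=C1C[C@H](OC(C)=O)[C@@H](C(C)C)[C@H](OC(C)=O)[C@@H]2[C@@H]1C[C@H](OC(C)=O)[C@@]2(C)O | target

**Count and risks**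

Total steps: 18. Longest linear sequence: 17 (steps 1–11 and 13–18; step 12 is a side branch).

Steps most likely to fail:

1. Step 16. The aldehyde may be attacked on its other face if the closed, oxygen-axial ene array competes (C8 epimer), or the developing C10 cation may lose a ring proton instead of the methyl hydrogen (endocyclic alkene isomers).

2. Step 7. Silylation may occur at the less substituted (C2) enol, so that step 8 would oxidise C2, and the subsequent oxidation may show poor facial selectivity. Fallback: setting out from 8, autoxidation of the equilibrating enolate (Cs2CO3, O2, P(OEt)3, DMSO, rt) would hydroxylate the tertiary α-carbon through the C4 hydroperoxide F1, which the phosphite reduces in the flask, and would come back to the route at 11.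

3. Step 13. Addition of the hindered isovaleryl titanium enolate to the neopentyl-type aldehyde may be slow, with competing loss of the β-silyloxy group of 14 under the Lewis acid, or auxiliary control may erode. Fallback: setting out from 14, a boron-mediated Evans aldol with commercial (S)-4-benzyl-3-(3-methylbutanoyl)oxazolidin-2-one (Bu2BOTf, Et3N, CH2Cl2, −78 → 0 °C; H2O2, pH 7 buffer) would give the syn oxazolidinone adduct F2. Silylation (TESOTf, 2,6-lutidine) would give the triethylsilyl ether F3, reductive removal of the auxiliary (LiBH4, MeOH, THF, 0 °C) the primary alcohol F4, and Dess–Martin oxidation would come back to the route at 21.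

Further compounds
F1 | step 7 | methyl (1R,2S,5S)-2-hydroperoxy-2-methyl-3-oxo-5-(prop-1-en-2-yl)cyclopentane-1-carboxylate | COC(=O)[C@@H]1[C@@H](C(C)=C)CC(=O)[C@@]1(C)OO
F2 | step 13 | (S)-4-benzyl-3-[(2S,3R)-3-hydroxy-2-isopropyl-3-[(1S,2S,3S,5S)-2-methyl-5-(prop-1-en-2-yl)-2,3-bis(triethylsilyloxy)cyclopentyl]propanoyl]oxazolidin-2-one | O=C1OC[C@H](Cc2ccccc2)N1C(=O)[C@@H](C(C)C)[C@H](O)[C@@H]1[C@@H](C(C)=C)C[C@H](O[Si](CC)(CC)CC)[C@@]1(C)O[Si](CC)(CC)CC
F3 | step 13 | O-triethylsilyl ether of F2 at the aldol (C6) hydroxyl | O=C1OC[C@H](Cc2ccccc2)N1C(=O)[C@@H](C(C)C)[C@H](O[Si](CC)(CC)CC)[C@@H]1[C@@H](C(C)=C)C[C@H](O[Si](CC)(CC)CC)[C@@]1(C)O[Si](CC)(CC)CC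
F4 | step 13 | primary alcohol corresponding to 21 (CH2OH in place of CHO, same configuration at all centres) | OC[C@@H](C(C)C)[C@H](O[Si](CC)(CC)CC)[C@@H]1[C@@H](C(C)=C)C[C@H](O[Si](CC)(CC)CC)[C@@]1(C)O[Si](CC)(CC)CC
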